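**Plan**

1. Cuts, in retrosynthetic order: the three MOM ethers; the B‑ring C1′–C2 bond, giving a 6‑geranyl‑5‑hydroxy‑7‑(MOM‑oxy)chromone and a 3‑methoxy‑4,5‑bis(MOM‑oxy)phenylboronic acid; the C6–C1″ geranyl bond (6‑iodochromone + geranylstannane); the aryl C–B bond (protected 3‑methoxycatechol).
2. Enabling feature: C2, the only stereocentre, is the β‑carbon of the C2=C3–C4=O enone of the pyranone (C) ring and is the atom that carries the B ring. A flat 4H‑chromen‑4‑one can therefore accept the whole B ring as an aryl nucleophile, with C2 set in the same event.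
3. Forward order: the A/C bicycle is bought intact (5,7‑dihydroxychromone), so the O1–C8a bond is fixed from the start and the 6‑ versus 8‑geranyl ambiguity of a chalcone closure cannot arise. Then 7‑O‑MOM, C6 iodination directed by the chelated 5‑OH, and Stille geranylation.
4. B ring: 3‑methoxycatechol, bis‑MOM ether, Ir‑catalysed C–H borylation at the only unhindered C–H, hydrolysis to the boronic acid.
5. Union and stereochemistry: Rh(I)/chiral diene 1,4‑addition under catalyst control (Re‑face arylation of C2 gives 2S), then mild acidic removal of the MOM groups.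

Key step: step 8

Assumption: 5,7‑dihydroxychromone, 3‑methoxycatechol and geranyl chloride are taken as catalogue chemicals, and the hand of the chiral diene that gives Re‑face arylation is to be assigned on a small run from the CD pattern typical of (2S)‑flavanones before material is committed.

**Route**

Step 1
Reactants: 1 5,7‑dihydroxy‑4H‑chromen‑4‑one
Product: 2 5‑hydroxy‑7‑(methoxymethoxy)‑4H‑chromen‑4‑one
Conditions: MOMCl (1.1 equiv), iPr2NEt (1.5 equiv), CH2Cl2, 0 °C to rt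
Reagents that add atoms: chloromethyl methyl ether (MOMCl), COCCl
Why: Williamson‑type O‑alkylation should occur only at the acidic, unchelated 7‑OH, because the 5‑OH is held in a hydrogen bond to the C4 carbonyl.

Step 2
Reactants: 2 5‑hydroxy‑7‑(methoxymethoxy)‑4H‑chromen‑4‑one
Product: 3 5‑hydroxy‑6‑iodo‑7‑(methoxymethoxy)‑4H‑chromen‑4‑one
Conditions: BnMe3N·ICl2 (1.05 equiv), CaCO3 (1.5 equiv), CH2Cl2/MeOH (5:2), rt, dark
Reagents that add atoms: benzyltrimethylammonium dichloroiodate, C[N+](C)(C)Cc1ccccc1.Cl[I-]Cl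
Why: Electrophilic aromatic iodination of a 5‑hydroxy‑7‑alkoxy benzopyranone should go ortho to the free chelated 5‑OH (C6), as is the pattern for 5‑hydroxy‑7‑alkoxyflavones, while CaCO3 buffers the HCl so the MOM ether survives.

Step 3
Reactants: 4 geranyl chloride, (2E)‑1‑chloro‑3,7‑dimethylocta‑2,6‑diene
Product: 5 tributyl[(2E)‑3,7‑dimethylocta‑2,6‑dien‑1‑yl]stannane
Conditions: Bu3SnH, LDA, THF, 0 °C; then 4, −78 °C to rt
Reagents that add atoms: tributyltin hydride, CCCC[SnH](CCCC)CCCC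
Why: SN2 displacement of the primary allylic chloride by tributylstannyllithium should give the linear stannane without touching the E‑configured C2=C3 bond.

Step 4
Reactants: 3 5‑hydroxy‑6‑iodo‑7‑(methoxymethoxy)‑4H‑chromen‑4‑one; 5 tributyl[(2E)‑3,7‑dimethylocta‑2,6‑dien‑1‑yl]stannane
Product: 6 6‑[(2E)‑3,7‑dimethylocta‑2,6‑dien‑1‑yl]‑5‑hydroxy‑7‑(methoxymethoxy)‑4H‑chromen‑4‑one
Conditions: Pd2(dba)3 (2.5 mol %), P(2‑furyl)3 (10 mol %), DMF (degassed), 80 °C
Reagents that add atoms: none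
Why: Stille coupling of an aryl iodide with a 3,3‑disubstituted allylstannane should end with reductive elimination at the unsubstituted allyl terminus (linear geranyl arene), and the E geometry should hold because syn/anti exchange would need a tertiary σ‑allyl palladium.

Step 5
Reactants: 7 3‑methoxybenzene‑1,2‑diol (3‑methoxycatechol)
Product: 8 1‑methoxy‑2,3‑bis(methoxymethoxy)benzene
Conditions: NaH (2.4 equiv), DMF, 0 °C; MOMCl (2.4 equiv), 0 °C to rt
Reagents that add atoms: chloromethyl methyl ether (MOMCl), COCCl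
Why: Double Williamson etherification of the catechol dianion is routine and gives ethers that tolerate the borylation and the rhodium step.

Step 6
Reactants: 8 1‑methoxy‑2,3‑bis(methoxymethoxy)benzene
Product: 9 2‑[3‑methoxy‑4,5‑bis(methoxymethoxy)phenyl]‑4,4,5,5‑tetramethyl‑1,3,2‑dioxaborolane
Conditions: [Ir(OMe)(cod)]2 (1.5 mol %), dtbpy (3 mol %), B2pin2 (1.0 equiv), THF, 80 °C
Reagents that add atoms: bis(pinacolato)diboron, CC1(C)OB(OC1(C)C)B1OC(C)(C)C(C)(C)O1
Why: Sterically controlled Ir‑catalysed C–H borylation of a 1,2,3‑trisubstituted benzene should take place at C5, the only C–H with no ortho substituent.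

Step 7
Reactants: 9 2‑[3‑methoxy‑4,5‑bis(methoxymethoxy)phenyl]‑4,4,5,5‑tetramethyl‑1,3,2‑dioxaborolane
Product: 10 [3‑methoxy‑4,5‑bis(methoxymethoxy)phenyl]boronic acid
Conditions: NaIO4 (3 equiv), NH4OAc (3 equiv), acetone/H2O (1:1), rt
Reagents that add atoms: water, O
Why: Hydrolysis of the pinacol boronate is driven by periodate cleavage of the released pinacol at near‑neutral pH, which the MOM ethers should tolerate.

Step 8
Reactants: 6 6‑[(2E)‑3,7‑dimethylocta‑2,6‑dien‑1‑yl]‑5‑hydroxy‑7‑(methoxymethoxy)‑4H‑chromen‑4‑one; 10 [3‑methoxy‑4,5‑bis(methoxymethoxy)phenyl]boronic acid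
Product: 11 (2S)‑6‑[(2E)‑3,7‑dimethylocta‑2,6‑dien‑1‑yl]‑5‑hydroxy‑2‑[3‑methoxy‑4,5‑bis(methoxymethoxy)phenyl]‑7‑(methoxymethoxy)‑2,3‑dihydro‑4H‑chromen‑4‑one
Conditions: [RhCl(C2H4)2]2 (2.5 mol %), chiral diene Ph‑bod* (2,5‑diphenylbicyclo[2.2.2]octa‑2,5‑diene, antipode giving Re‑face arylation, 5.5 mol %), 10 (2.5 equiv), aq. KOH (10 mol %), toluene/H2O (10:1), 30 °C
Reagents that add atoms: none
Why: This is a Hayashi–Miyaura‑type Rh(I)‑catalysed asymmetric 1,4‑addition of an arylboronic acid, a reaction type established for chromones: boron‑to‑rhodium transmetalation gives an aryl–Rh(I)(diene) species, the C2=C3 bond of the pyranone ring inserts with the aryl group going to C2, and the oxa‑π‑allyl rhodium enolate is protonated at C3 by water, which regenerates Rh–OH. No ring is closed; the step only forms the C2–C1′ bond that joins the two halves. The new C2 stereocentre is set under pure catalyst control, since the substrate is achiral and flat: the C2‑symmetric diene shields one enantioface of the bound enone, and the antipode is used that delivers the aryl group to the Re face of C2, which corresponds to 2S. The step needs 1,4‑ over 1,2‑selectivity and must spare the geranyl alkenes; insertion into the conjugated C2=C3 bond should be far faster than into the unactivated trisubstituted alkenes or the hydrogen‑bonded C4 carbonyl, and low temperature with only catalytic base limits a second aryl transfer to C4. The free 5‑OH, hydrogen‑bonded to C4=O, raises the electrophilicity of C2, and the near‑neutral medium should keep the product from opening to the chalcone, so C2 is not scrambled and the O1–C8a connectivity (6‑ and not 8‑geranyl) cannot change.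

Step 9
Reactants: 11 (2S)‑6‑[(2E)‑3,7‑dimethylocta‑2,6‑dien‑1‑yl]‑5‑hydroxy‑2‑[3‑methoxy‑4,5‑bis(methoxymethoxy)phenyl]‑7‑(methoxymethoxy)‑2,3‑dihydro‑4H‑chromen‑4‑one
Product: 12 (2S)‑2‑(3,4‑dihydroxy‑5‑methoxyphenyl)‑6‑[(2E)‑3,7‑dimethylocta‑2,6‑dien‑1‑yl]‑5,7‑dihydroxy‑2,3‑dihydro‑4H‑chromen‑4‑one (CNP0110161.1)
Conditions: 3 M aq. HCl/MeOH (1:5), 40–45 °C, stopped at full conversion
Reagents that add atoms: none
Why: Acid‑catalysed transacetalisation of the three aryl MOM ethers to methanol is the standard final deprotection for prenylated and geranylated flavanones and, run dilute and warm but not hot, should spare the geranyl alkenes and the C2 configuration.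

**Compound list**

1 | 5,7‑dihydroxy‑4H‑chromen‑4‑one | O=c1ccoc2cc(O)cc(O)c12 | starting material
2 | 5‑hydroxy‑7‑(methoxymethoxy)‑4H‑chromen‑4‑one | O=c1ccoc2cc(OCOC)cc(O)c12 | intermediate
3 | 5‑hydroxy‑6‑iodo‑7‑(methoxymethoxy)‑4H‑chromen‑4‑one | O=c1ccoc2cc(OCOC)c(I)c(O)c12 | intermediate
4 | geranyl chloride, (2E)‑1‑chloro‑3,7‑dimethylocta‑2,6‑diene | CC(C)=CCC/C(C)=C/CCl | starting material
5 | tributyl[(2E)‑3,7‑dimethylocta‑2,6‑dien‑1‑yl]stannane | CCCC[Sn](CCCC)(CCCC)C/C=C(\C)CCC=C(C)C | intermediate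
6 | 6‑[(2E)‑3,7‑dimethylocta‑2,6‑dien‑1‑yl]‑5‑hydroxy‑7‑(methoxymethoxy)‑4H‑chromen‑4‑one | O=c1ccoc2cc(OCOC)c(C/C=C(\C)CCC=C(C)C)c(O)c12 | intermediate
7 | 3‑methoxybenzene‑1,2‑diol | COc1cccc(O)c1O | starting material
8 | 1‑methoxy‑2,3‑bis(methoxymethoxy)benzene | COCOc1cccc(OC)c1OCOC | intermediate
9 | 2‑[3‑methoxy‑4,5‑bis(methoxymethoxy)phenyl]‑4,4,5,5‑tetramethyl‑1,3,2‑dioxaborolane | COCOc1cc(B2OC(C)(C)C(C)(C)O2)cc(OC)c1OCOC | intermediate
10 | [3‑methoxy‑4,5‑bis(methoxymethoxy)phenyl]boronic acid | COCOc1cc(B(O)O)cc(OC)c1OCOC | intermediate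
11 | (2S)‑6‑[(2E)‑3,7‑dimethylocta‑2,6‑dien‑1‑yl]‑5‑hydroxy‑2‑[3‑methoxy‑4,5‑bis(methoxymethoxy)phenyl]‑7‑(methoxymethoxy)‑2,3‑dihydro‑4H‑chromen‑4‑one | COc1cc([C@@H]2CC(=O)c3c(cc(OCOC)c(C/C=C(\C)CCC=C(C)C)c3O)O2)cc(OCOC)c1OCOC | intermediate
12 | (2S)‑2‑(3,4‑dihydroxy‑5‑methoxyphenyl)‑6‑[(2E)‑3,7‑dimethylocta‑2,6‑dien‑1‑yl]‑5,7‑dihydroxy‑2,3‑dihydro‑4H‑chromen‑4‑one | COc1cc([C@@H]2CC(=O)c3c(cc(O)c(C/C=C(\C)CCC=C(C)C)c3O)O2)cc(O)c1O | target

**Count and risks**

Total steps: 9. Longest linear sequence: 5 steps (1 → 2 → 3 → 6 → 11 → 12, or equally 7 → 8 → 9 → 10 → 11 → 12).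

Steps most likely to fail:

Step 8. What may go wrong: slow carbometalation of the electron‑rich, chelated pyranone so that protodeboronation of the aryl donor wins; a second aryl transfer to C4 of the product; insufficient facial discrimination; base‑induced ring opening that erodes the C2 configuration. Fallback, in which the stereochemistry comes from separation instead of catalyst control: setting out from 6 and 10, the union is run without a chiral ligand under the most active achiral catalyst of this reaction class, [Rh(OH)(cod)]2 in dioxane/H2O at 40–50 °C. This should give racemic 6‑[(2E)‑3,7‑dimethylocta‑2,6‑dien‑1‑yl]‑5‑hydroxy‑2‑[3‑methoxy‑4,5‑bis(methoxymethoxy)phenyl]‑7‑(methoxymethoxy)‑2,3‑dihydro‑4H‑chromen‑4‑one F1. The enantiomers are then separated by preparative SFC on a polysaccharide chiral stationary phase, and the (2S)‑antipode is 11, where the route is rejoined.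

Step 4. What may go wrong: allylic transposition at the η3‑allylpalladium stage (branched, linalyl‑type coupling), E/Z erosion, or slow oxidative addition at the doubly ortho‑substituted C6–I bond followed by protodeiodination. Fallback with reversed polarity (aryl nucleophile, geranyl electrophile, no π‑allyl metal): setting out from 3, the 5‑OH is capped (NaH, MOMCl, DMF, 0 °C) to give 6‑iodo‑5,7‑bis(methoxymethoxy)‑4H‑chromen‑4‑one F2. Iodine–magnesium exchange with iPrMgCl·LiCl in THF at −40 °C gives [5,7‑bis(methoxymethoxy)‑4‑oxo‑4H‑chromen‑6‑yl]magnesium chloride F3, used in situ. This is alkylated at the primary carbon of geranyl bromide under CuBr·SMe2 catalysis (SN2, E geometry untouched) to give 6‑[(2E)‑3,7‑dimethylocta‑2,6‑dien‑1‑yl]‑5,7‑bis(methoxymethoxy)‑4H‑chromen‑4‑one F4. The peri 5‑O‑MOM group, activated by the neighbouring C4 carbonyl, is then cleaved selectively with dilute HCl in MeOH/THF at 0 °C, which returns the route at 6.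

Step 9. What may go wrong: acid‑promoted cyclisation of the geranyl C2″=C3″ alkene onto the flanking 5‑ or 7‑OH (chroman formation), addition of methanol to the terminal alkene, or epimerisation at C2 through reversible opening of the pyranone ring. Fallback with fluoride‑labile silyl ethers in place of MOM, so that no acid is needed at the end:
- A‑ring side: setting out from 1, TIPSCl/imidazole in DMF should give 5‑hydroxy‑7‑[(triisopropylsilyl)oxy]‑4H‑chromen‑4‑one F5. The conditions of step 2 then give 5‑hydroxy‑6‑iodo‑7‑[(triisopropylsilyl)oxy]‑4H‑chromen‑4‑one F6, and those of step 4 (with 5) give 6‑[(2E)‑3,7‑dimethylocta‑2,6‑dien‑1‑yl]‑5‑hydroxy‑7‑[(triisopropylsilyl)oxy]‑4H‑chromen‑4‑one F7.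
- B‑ring side: setting out from 7, TBSCl/imidazole gives 1,2‑bis[(tert‑butyldimethylsilyl)oxy]‑3‑methoxybenzene F8. The conditions of steps 6 and 7 then give 2‑{3,4‑bis[(tert‑butyldimethylsilyl)oxy]‑5‑methoxyphenyl}‑4,4,5,5‑tetramethyl‑1,3,2‑dioxaborolane F9 and {3,4‑bis[(tert‑butyldimethylsilyl)oxy]‑5‑methoxyphenyl}boronic acid F10.
- Union and release: F7 and F10 under the conditions of step 8 give (2S)‑2‑{3,4‑bis[(tert‑butyldimethylsilyl)oxy]‑5‑methoxyphenyl}‑6‑[(2E)‑3,7‑dimethylocta‑2,6‑dien‑1‑yl]‑5‑hydroxy‑7‑[(triisopropylsilyl)oxy]‑2,3‑dihydro‑4H‑chromen‑4‑one F11. Et3N·3HF in THF at 0 °C to rt then removes all three silyl groups and returns the route at 12.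

**Further compounds**

F1 | step 8 | racemic 6‑[(2E)‑3,7‑dimethylocta‑2,6‑dien‑1‑yl]‑5‑hydroxy‑2‑[3‑methoxy‑4,5‑bis(methoxymethoxy)phenyl]‑7‑(methoxymethoxy)‑2,3‑dihydro‑4H‑chromen‑4‑one | COc1cc(C2CC(=O)c3c(cc(OCOC)c(C/C=C(\C)CCC=C(C)C)c3O)O2)cc(OCOC)c1OCOC
F2 | step 4 | 6‑iodo‑5,7‑bis(methoxymethoxy)‑4H‑chromen‑4‑one | O=c1ccoc2cc(OCOC)c(I)c(OCOC)c12
F3 | step 4 | [5,7‑bis(methoxymethoxy)‑4‑oxo‑4H‑chromen‑6‑yl]magnesium chloride | O=c1ccoc2cc(OCOC)c([Mg]Cl)c(OCOC)c12
F4 | step 4 | 6‑[(2E)‑3,7‑dimethylocta‑2,6‑dien‑1‑yl]‑5,7‑bis(methoxymethoxy)‑4H‑chromen‑4‑one | O=c1ccoc2cc(OCOC)c(C/C=C(\C)CCC=C(C)C)c(OCOC)c12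
F5 | step 9 | 5‑hydroxy‑7‑[(triisopropylsilyl)oxy]‑4H‑chromen‑4‑one | O=c1ccoc2cc(O[Si](C(C)C)(C(C)C)C(C)C)cc(O)c12
F6 | step 9 | 5‑hydroxy‑6‑iodo‑7‑[(triisopropylsilyl)oxy]‑4H‑chromen‑4‑one | O=c1ccoc2cc(O[Si](C(C)C)(C(C)C)C(C)C)c(I)c(O)c12
F7 | step 9 | 6‑[(2E)‑3,7‑dimethylocta‑2,6‑dien‑1‑yl]‑5‑hydroxy‑7‑[(triisopropylsilyl)oxy]‑4H‑chromen‑4‑one | O=c1ccoc2cc(O[Si](C(C)C)(C(C)C)C(C)C)c(C/C=C(\C)CCC=C(C)C)c(O)c12
F8 | step 9 | 1,2‑bis[(tert‑butyldimethylsilyl)oxy]‑3‑methoxybenzene | COc1cccc(O[Si](C)(C)C(C)(C)C)c1O[Si](C)(C)C(C)(C)C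
F9 | step 9 | 2‑{3,4‑bis[(tert‑butyldimethylsilyl)oxy]‑5‑methoxyphenyl}‑4,4,5,5‑tetramethyl‑1,3,2‑dioxaborolane | COc1cc(B2OC(C)(C)C(C)(C)O2)cc(O[Si](C)(C)C(C)(C)C)c1O[Si](C)(C)C(C)(C)C
F10 | step 9 | {3,4‑bis[(tert‑butyldimethylsilyl)oxy]‑5‑methoxyphenyl}boronic acid | COc1cc(B(O)O)cc(O[Si](C)(C)C(C)(C)C)c1O[Si](C)(C)C(C)(C)C
F11 | step 9 | (2S)‑2‑{3,4‑bis[(tert‑butyldimethylsilyl)oxy]‑5‑methoxyphenyl}‑6‑[(2E)‑3,7‑dimethylocta‑2,6‑dien‑1‑yl]‑5‑hydroxy‑7‑[(triisopropylsilyl)oxy]‑2,3‑dihydro‑4H‑chromen‑4‑one | COc1cc([C@@H]2CC(=O)c3c(cc(O[Si](C(C)C)(C(C)C)C(C)C)c(C/C=C(\C)CCC=C(C)C)c3O)O2)cc(O[Si](C)(C)C(C)(C)C)c1O[Si](C)(C)C(C)(C)C
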